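Over the last 10.0 min of the larch run, which is this very flask followed so far, other capture product gained 2 percentage points, and target gained less, 1 point.

| flask | starting material | first nucleophile | solid second nucleophile | remark | time |
|---|---|---|---|---|---|
| larch | 20 mM | 16 mM | 14 mM | the very flask that is asked about, followed so far |  |
| flask | 20 mM | 16.0 mM | 14.0 mM |  | 2.0 h |

larch run (percent of the starting material charged)

| time / min | other capture product / % | target / % |
|---|---|---|
| 6.00 | 0.5 | 4.0 |
| 15.0 | 0.5 | 7.8 |
| 20.0 | 2.0 | 10.2 |
| 30.0 | 3.5 | 12.3 |
| 40.0 | 5.3 | 14.2 |
| 50.0 | 7.3 | 15.2 |

(scatter of a reading: 0.3 percentage points)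

- the numbers in the tables scatter with a standard deviation of 0.3 percentage points
- at the start none of the solid second nucleophile is in solution

* ratio of other capture product to target at 3.0 min
* ratio of other capture product to target at 2.0 h
* which of other capture product and target there is more of at 2.0 h

I take the short-lived common intermediate as steady at each moment, so the rates of making other capture product and target stand in proportion to dissolved [second nucleophile] over [first nucleophile], times a selectivity factor. That [second nucleophile] climbs from zero, so early on the ratio of other capture product to target should grow in step with time. My capture clock, the ratio divided by the time, reads 0.00961 min⁻¹ at 50.0 min and 0.00949 min⁻¹ at 30.0 min. At 3.0 min it gives 0.0288.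

For 2.0 h I bracket. Other capture product, kept at its gain since 30.0 min, reaches 20.6 %. If target kept its last gain, it would reach 22.2 %, a ratio of 0.928. But its gain in the readings just fell by half, so I tighten my estimated floor by holding target at its last reading: 1.36. Let it instead lose as fast as it last gained, and it stands at 8.20 %, my ceiling of 2.51. I commit to the geometric middle, 1.85.

The forecast says 0.015 and 1.1, with other capture product ahead: “Other probably just leads, though saturation could reverse this.” Its late ratio lies below my floor.

The flask gives 0.0264 and 1.84, inside the bracket, with other capture product ahead, 22.0 % against 11.9 %.

    starting material ⇌ intermediate (K = 0.00140, k = 0.0320 min⁻¹)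
    first nucleophile + intermediate → target (k = 400 M⁻¹ min⁻¹)
    second nucleophile + intermediate → other capture product (k = 1100 M⁻¹ min⁻¹)
    target → over-reaction product (k = 0.0180 min⁻¹)
    solid second nucleophile ⇌ second nucleophile, rate k5*(cs5 - [second nucleophile]) while solid is left; crystals form when [second nucleophile] > cs5 (solubility = 9.20 mM, k = 0.0110 min⁻¹)
    intermediate → side product (k = 0.0190 min⁻¹)

The clock's 0.0288 stands against 0.0264. With 64 mM of first nucleophile in a neighbour flask, a quarter of the clock gives 0.00720 at 3.0 min, and that flask gives 0.00658. In this flask the half-life of target by its loss to over-reaction product alone is 0.64 h, shorter than the 2.0 h run. At 2.00 h this flask holds 26.9 % over-reaction product against 11.9 % target.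

All runs stem from a simulated flask with made-up constants.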